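**Retrosynthetic overview**
1. The target comes from a fully assembled germacranolide that carries only a C9/C10 acetonide and a C3 silyl ether; acid removes both at the end.
2. The ten-membered carbocycle and the α-methylene-γ-lactone come from a five-to-ten ring expansion of a cyclopentanol: the C1–C7 bond of a tertiary homoallylic zinc alkoxide breaks and C7 re-bonds to a tethered C6 enal, with the lactone closing in the same flask.
3. The cyclopentanol comes from an aldol-type union of a (Z)-configured C2–C6 bromoketone (from 3-methylfuran-2(5H)-one) with a cyclopentenone; hydroxyl-directed dihydroxylation sets C9 and C10, and a Corey–Bakshi–Shibata reduction sets C3.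
4. The cyclopentenone (C1, C7–C14 and the acrylate) comes from a Piancatelli rearrangement of the Morita–Baylis–Hillman adduct of 3-methylfurfural and isopropyl acrylate, followed by enzymatic resolution and Mitsunobu inversion with tiglic acid (C8).
5. Ring order: cyclopentenone first, then the dioxolane protecting ring, then the ten-membered carbocycle and the γ-lactone together in the key step.

Assumption: the SMILES is read as the (3S,4Z,6R,7S,8S,9S,10S) isomer; carbons are labelled C1–C15 as in germacranolides (C1 ketone, C3 carbinol, C4=C5, C6 lactone carbinol, C7, C8 tiglate carbinol, C9, C10 carbinol bearing methyl C14, C11=C13 methylene, C12 carboxyl, C15 methyl on C4) and these labels are used for every intermediate.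

**Step 1**
Reactants: 1 3-methylfuran-2-carbaldehyde; 2 propan-2-yl prop-2-enoate
Product: 3 racemic propan-2-yl 2-[hydroxy(3-methylfuran-2-yl)methyl]prop-2-enoate
Conditions: 1,4-diazabicyclo[2.2.2]octane (1 equiv), neat, rt, 4 d
Reagents that add atoms: none
Why: Morita–Baylis–Hillman reaction, in which the amine adds to the acrylate and the resulting enolate attacks the reactive furan aldehyde; the carbinol centre is racemic and is erased in step 2, while the acrylate carbons become C11–C13 and the aldehyde carbon becomes C7.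

**Step 2**
Reactants: 3 racemic furyl carbinol
Product: 4 racemic trans propan-2-yl 2-(5-hydroxy-3-methyl-2-oxocyclopent-3-en-1-yl)prop-2-enoate
Conditions: Dy(OTf)3 (10 mol %), MeCN/H2O 5:1, 80 °C
Reagents that add atoms: water, O
Why: Piancatelli rearrangement, in which ionisation of the furyl carbinol, attack of water at C5 of the furan, ring opening and conrotatory 4π closure of the hydroxypentadienyl cation give the 4-hydroxy-5-substituted cyclopentenone with C7 and C8 substituents trans, the furan 3-methyl ending as the enone α-methyl (C14 on C10).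

**Step 3**
Reactants: 4 racemic trans hydroxy enone
Product: 5 propan-2-yl 2-[(1R,5S)-5-hydroxy-3-methyl-2-oxocyclopent-3-en-1-yl]prop-2-enoate
Conditions: Burkholderia cepacia lipase (immobilised), vinyl acetate (3 equiv), MTBE, 30 °C, to about 52 % conversion, chromatography
Reagents that add atoms: none
Why: Enzymatic kinetic resolution by lipase transesterification, in which (Kazlauskas rule, branched C7 side as the large group) the (1S,5R) alcohol is acetylated and the (1R,5S) alcohol is left, fixing the absolute configuration of the route.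

**Step 4**
Reactants: 5 (1R,5S) hydroxy enone; 6 (2E)-2-methylbut-2-enoic acid
Product: 7 propan-2-yl 2-[(1R,5R)-3-methyl-5-{[(2E)-2-methylbut-2-enoyl]oxy}-2-oxocyclopent-3-en-1-yl]prop-2-enoate
Conditions: PPh3, diisopropyl azodicarboxylate, THF, 0 °C to rt
Reagents that add atoms: none
Why: Mitsunobu esterification, in which SN2 displacement of the alkoxyphosphonium by tiglate inverts C8, giving the ester with the target configuration at C8 and cis to the C7 substituent; β-elimination is disfavoured because it would give a cyclopentadienone.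

**Step 5**
Reactants: 8 3-methylfuran-2(5H)-one
Product: 9 (2Z)-4-hydroxy-N-methoxy-N,2-dimethylbut-2-enamide
Conditions: MeNH(OMe)·HCl, AlMe3, CH2Cl2, 0 °C to rt; aqueous Rochelle salt/HCl work-up
Reagents that add atoms: N,O-dimethylhydroxylamine hydrochloride, CNOC.Cl
Why: Weinreb aminolysis of the lactone by the aluminium amide, which carries the ring-enforced Z geometry of the butenolide (future C4=C5) into the open chain.

**Step 6**
Reactants: 9 hydroxy Weinreb amide
Product: 10 (2Z)-N-methoxy-N,2-dimethyl-4-[(triethylsilyl)oxy]but-2-enamide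
Conditions: Et3SiCl, imidazole, CH2Cl2, 0 °C
Reagents that add atoms: chlorotriethylsilane, CC[Si](Cl)(CC)CC
Why: Silylation of the primary allylic alcohol stops relactonisation and masks the oxygen that later becomes the C6 aldehyde.

**Step 7**
Reactants: 10 silylated Weinreb amide
Product: 11 (3Z)-1-bromo-3-methyl-5-[(triethylsilyl)oxy]pent-3-en-2-one
Conditions: CH2Br2, MeLi·LiBr, THF, −78 °C; aqueous NH4Cl
Reagents that add atoms: dibromomethane, BrCBr
Why: Carbenoid homologation of a Weinreb amide, in which LiCH2Br adds once to give a stable chelated tetrahedral intermediate that collapses on work-up to the α-bromoketone whose CH2 becomes C2.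

**Step 8**
Reactants: 11 bromoketone; 7 tiglate enone
Product: 13 propan-2-yl 2-[(1R,2R,5R)-2-hydroxy-3-methyl-2-{(3Z)-3-methyl-2-oxo-5-[(triethylsilyl)oxy]pent-3-en-1-yl}-5-{[(2E)-2-methylbut-2-enoyl]oxy}cyclopent-3-en-1-yl]prop-2-enoate, via samarium enolate 12 (not isolated)
Conditions: SmI2 (2.1 equiv), THF, −78 °C, 10 min; then 7, −78 °C, 30 min; aqueous NH4Cl at −78 °C
Reagents that add atoms: none
Why: Samarium Reformatsky-type aldol, in which two-electron reduction of the bromoketone gives the non-basic trivalent samarium enolate that adds 1,2 to the cyclopentenone carbonyl from the face anti to the C7 and C8 substituents, setting C1 with its hydroxyl cis to the C8 ester.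

**Step 9**
Reactants: 13 tertiary allylic alcohol
Product: 15 propan-2-yl 2-[(1R,2R,3S,4S,5S)-2,3,4-trihydroxy-3-methyl-2-{(3Z)-3-methyl-2-oxo-5-[(triethylsilyl)oxy]pent-3-en-1-yl}-5-{[(2E)-2-methylbut-2-enoyl]oxy}cyclopentyl]prop-2-enoate, via osmate ester 14 (not isolated)
Conditions: OsO4 (1.05 equiv), TMEDA (1.1 equiv), CH2Cl2, −78 °C; then aqueous Na2SO3, THF, rt
Reagents that add atoms: osmium tetroxide, O=[Os](=O)(=O)=O
Why: Hydrogen-bond-directed syn dihydroxylation, in which the OsO4–diamine complex is delivered by the tertiary allylic C1 hydroxyl to the only electron-rich alkene (the enone, acrylate and tiglate alkenes are electron-poor), setting C9 and C10 with both new hydroxyls cis to O1 and O8.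

**Step 10**
Reactants: 15 triol
Product: 16 C9/C10 acetonide of 15 with the C1 hydroxyl free
Conditions: 2,2-dimethoxypropane, pyridinium p-toluenesulfonate (5 mol %), CH2Cl2, 0 °C to rt
Reagents that add atoms: 2,2-dimethoxypropane, COC(C)(C)OC
Why: Acetonide formation occurs on the cis secondary/tertiary diol in preference to the tertiary/tertiary pair, protecting the future α-ketol and blocking tiglate migration to O9.

**Step 11**
Reactants: 16 acetonide enone
Product: 17 C3 (S) allylic alcohol of 16
Conditions: (R)-1-methyl-3,3-diphenyltetrahydro-1H,3H-pyrrolo[1,2-c][1,3,2]oxazaborole (0.5 equiv), catecholborane (2.5 equiv), toluene, −78 °C; pH 7 buffer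
Reagents that add atoms: none
Why: Corey–Bakshi–Shibata reduction, in which reagent-controlled 1,2-hydride delivery to the α-methyl enone (alkenyl as the large group) sets C3 as S independently of the distant ring stereocentres.

**Step 12**
Reactants: 17 diol
Product: 18 C3 tert-butyldimethylsilyl ether of 17
Conditions: t-BuMe2SiCl, imidazole, DMF, rt
Reagents that add atoms: tert-butyl(chloro)dimethylsilane, CC(C)(C)[Si](C)(C)Cl
Why: Silylation is selective for the secondary allylic C3 hydroxyl over the tertiary C1 hydroxyl, and it prevents the (Z)-γ-hydroxy enal of the next step from closing to a furan.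

**Step 13**
Reactants: 18 bis-silyl ether
Product: 19 (Z)-enal with free C1 hydroxyl
Conditions: (COCl)2, DMSO, CH2Cl2, −78 °C; then Et3N, −78 to −40 °C
Reagents that add atoms: none
Why: Swern oxidation applied directly to the primary triethylsilyl ether, in which the chlorosulfonium salt cleaves the Si–O bond and the alkoxysulfonium ylide gives the Z enal while the secondary silyl ether, the tertiary alcohol and the acetonide are untouched.

**Step 14**
Reactants: 19 cyclopentanol enal
Product: 23 protected lactone (target carrying the C3 silyl ether plus the C9/C10 acetonide), via ethylzinc alkoxide 20 (not isolated), via allylzinc ketoaldehyde 21 (not isolated), via macrocyclic zinc alkoxide 22 (not isolated)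
Conditions: ZnEt2 (1.0 equiv), toluene/THF 4:1, 0.002 M, 0 °C then 65 °C; aqueous NH4Cl
Reagents that add atoms: none
Why: Proposed new method: the ethylzinc alkoxide of the crowded all-cis tertiary homoallylic alcohol undergoes polar retro-allylation (C1–C7 heterolysis through a chair with C2 and C8 equatorial) to the C1 ketone and an (E)-2-(alkoxycarbonyl)allylzinc, which is captured at C7 by the tethered Z enal through a chair with the aldehyde substituent equatorial and the C8–C9 bond anti to the forming bond, so that C7 (S) and C6 (R) are set anti and the C6 alkoxide closes the trans lactone irreversibly, the net result being migration of C7 from C1 to C6 and expansion of the five-membered to the ten-membered carbocycle; the closest known reaction types are the fragmentation of hindered tertiary homoallylic zinc alkoxides to allylzinc reagents that add to aldehydes (allyl transfer) and the zinc-mediated 2-(alkoxycarbonyl)allylation–lactonisation of aldehydes, neither of which has been shown as a ring expansion.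

**Step 15**
Reactants: 23 protected lactone
Product: 24 CNP0106709.2
Conditions: CF3CO2H/H2O/THF 1:1:4, 0 °C to rt
Reagents that add atoms: none
Why: Acid hydrolysis of the acetonide and the allylic silyl ether frees the C3, C9 and C10 hydroxyls without touching a stereocentre, avoiding base that would trigger retro-aldol, α-ketol shift or tiglate migration.

**Compound list**
1 | 3-methylfuran-2-carbaldehyde | Cc1ccoc1C=O | starting material
2 | propan-2-yl prop-2-enoate (isopropyl acrylate) | C=CC(=O)OC(C)C | starting material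
3 | propan-2-yl 2-[hydroxy(3-methylfuran-2-yl)methyl]prop-2-enoate, racemate (both enantiomers given) | CC(C)OC(=O)C(=C)[C@@H](O)c1occc1C.CC(C)OC(=O)C(=C)[C@H](O)c1occc1C | intermediate
4 | propan-2-yl 2-[(1RS,5SR)-5-hydroxy-3-methyl-2-oxocyclopent-3-en-1-yl]prop-2-enoate, trans racemate (both enantiomers given) | CC(C)OC(=O)C(=C)[C@@H]1[C@@H](O)C=C(C)C1=O.CC(C)OC(=O)C(=C)[C@H]1[C@H](O)C=C(C)C1=O | intermediate
5 | propan-2-yl 2-[(1R,5S)-5-hydroxy-3-methyl-2-oxocyclopent-3-en-1-yl]prop-2-enoate | CC(C)OC(=O)C(=C)[C@@H]1[C@@H](O)C=C(C)C1=O | intermediate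
6 | (2E)-2-methylbut-2-enoic acid (tiglic acid) | C/C=C(\C)C(=O)O | starting material
7 | propan-2-yl 2-[(1R,5R)-3-methyl-5-{[(2E)-2-methylbut-2-enoyl]oxy}-2-oxocyclopent-3-en-1-yl]prop-2-enoate | CC(C)OC(=O)C(=C)[C@@H]1[C@H](OC(=O)/C(C)=C/C)C=C(C)C1=O | intermediate
8 | 3-methylfuran-2(5H)-one | CC1=CCOC1=O | starting material
9 | (2Z)-4-hydroxy-N-methoxy-N,2-dimethylbut-2-enamide | CON(C)C(=O)/C(C)=C\CO | intermediate
10 | (2Z)-N-methoxy-N,2-dimethyl-4-[(triethylsilyl)oxy]but-2-enamide | CON(C)C(=O)/C(C)=C\CO[Si](CC)(CC)CC | intermediate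
11 | (3Z)-1-bromo-3-methyl-5-[(triethylsilyl)oxy]pent-3-en-2-one | BrCC(=O)/C(C)=C\CO[Si](CC)(CC)CC | intermediate
12 | diiodo{[(3Z)-3-methyl-5-(triethylsilyloxy)penta-1,3-dien-2-yl]oxy}samarium (samarium enolate of 11) | C=C(O[Sm](I)I)/C(C)=C\CO[Si](CC)(CC)CC | intermediate (not isolated)
13 | propan-2-yl 2-[(1R,2R,5R)-2-hydroxy-3-methyl-2-{(3Z)-3-methyl-2-oxo-5-[(triethylsilyl)oxy]pent-3-en-1-yl}-5-{[(2E)-2-methylbut-2-enoyl]oxy}cyclopent-3-en-1-yl]prop-2-enoate | CC(C)OC(=O)C(=C)[C@@H]1[C@H](OC(=O)/C(C)=C/C)C=C(C)[C@@]1(O)CC(=O)/C(C)=C\CO[Si](CC)(CC)CC | intermediate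
14 | cyclic osmate ester of 13 across C9/C10 (hexavalent osmium glycolate, TMEDA-bound), oxygens cis to the C1 hydroxyl | CC(C)OC(=O)C(=C)[C@@H]1[C@H](OC(=O)/C(C)=C/C)[C@@H]2O[Os](=O)(=O)O[C@]2(C)[C@@]1(O)CC(=O)/C(C)=C\CO[Si](CC)(CC)CC.CN(C)CCN(C)C | intermediate (not isolated)
15 | propan-2-yl 2-[(1R,2R,3S,4S,5S)-2,3,4-trihydroxy-3-methyl-2-{(3Z)-3-methyl-2-oxo-5-[(triethylsilyl)oxy]pent-3-en-1-yl}-5-{[(2E)-2-methylbut-2-enoyl]oxy}cyclopentyl]prop-2-enoate | CC(C)OC(=O)C(=C)[C@@H]1[C@H](OC(=O)/C(C)=C/C)[C@H](O)[C@](C)(O)[C@@]1(O)CC(=O)/C(C)=C\CO[Si](CC)(CC)CC | intermediate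
16 | acetonide of 15: cis hydroxyls at ring positions 3 and 4 (C10 and C9) bridged as a 2,2-dimethyl-1,3-dioxolane, tertiary hydroxyl at position 2 (C1) free, configurations as in 15 | CC(C)OC(=O)C(=C)[C@@H]1[C@H](OC(=O)/C(C)=C/C)[C@@H]2OC(C)(C)O[C@]2(C)[C@@]1(O)CC(=O)/C(C)=C\CO[Si](CC)(CC)CC | intermediate
17 | 16 with the side-chain ketone reduced: side chain (2S,3Z)-2-hydroxy-3-methyl-5-[(triethylsilyl)oxy]pent-3-en-1-yl (C3 S) | CC(C)OC(=O)C(=C)[C@@H]1[C@H](OC(=O)/C(C)=C/C)[C@@H]2OC(C)(C)O[C@]2(C)[C@@]1(O)C[C@H](O)/C(C)=C\CO[Si](CC)(CC)CC | intermediate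
18 | 17 with the C3 hydroxyl as tert-butyldimethylsilyl ether | CC(C)OC(=O)C(=C)[C@@H]1[C@H](OC(=O)/C(C)=C/C)[C@@H]2OC(C)(C)O[C@]2(C)[C@@]1(O)C[C@H](O[Si](C)(C)C(C)(C)C)/C(C)=C\CO[Si](CC)(CC)CC | intermediate
19 | 18 with the CH2OSiEt3 terminus oxidised to the aldehyde: side chain (2S,3Z)-2-[(tert-butyldimethylsilyl)oxy]-3-methyl-5-oxopent-3-en-1-yl | CC(C)OC(=O)C(=C)[C@@H]1[C@H](OC(=O)/C(C)=C/C)[C@@H]2OC(C)(C)O[C@]2(C)[C@@]1(O)C[C@H](O[Si](C)(C)C(C)(C)C)/C(C)=C\C=O | intermediate
20 | ethylzinc alkoxide of 19 at the C1 oxygen | CC(C)OC(=O)C(=C)[C@@H]1[C@H](OC(=O)/C(C)=C/C)[C@@H]2OC(C)(C)O[C@]2(C)[C@@]1(O[Zn]CC)C[C@H](O[Si](C)(C)C(C)(C)C)/C(C)=C\C=O | intermediate (not isolated)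
21 | ring-opened (E)-allyl(ethyl)zinc keto-aldehyde: C1 ketone, C7=C11 double bond, ZnEt on C13, configurations (3S,8S,9S,10S) | O=C/C=C(C)\[C@@H](O[Si](C)(C)C(C)(C)C)CC(=O)[C@@]1(C)OC(C)(C)O[C@H]1[C@@H](OC(=O)/C(C)=C/C)/C=C(/C[Zn]CC)C(=O)OC(C)C | intermediate (not isolated)
22 | ten-membered ethylzinc C6-alkoxide isopropyl ester (C6–C7 bond formed, C11=C13 methylene restored), spatial arrangement at C3 and C6–C10 as in 23 | C=C(C(=O)OC(C)C)[C@H]1[C@H](O[Zn]CC)/C=C(/C)[C@@H](O[Si](C)(C)C(C)(C)C)CC(=O)[C@@]2(C)OC(C)(C)O[C@H]2[C@H]1OC(=O)/C(C)=C/C | intermediate (not isolated)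
23 | (3S,4Z,6R,7S,8S,9S,10S)-3-[(tert-butyldimethylsilyl)oxy]-9,10-(isopropylidenedioxy)-8-{[(2E)-2-methylbut-2-enoyl]oxy}-1-oxogermacra-4,11(13)-dien-12,6-olide | C=C1C(=O)O[C@@H]2/C=C(/C)[C@@H](O[Si](C)(C)C(C)(C)C)CC(=O)[C@@]3(C)OC(C)(C)O[C@H]3[C@@H](OC(=O)/C(C)=C/C)[C@@H]12 | intermediate
24 | CNP0106709.2, (3S,4Z,6R,7S,8S,9S,10S)-3,9,10-trihydroxy-8-{[(2E)-2-methylbut-2-enoyl]oxy}-1-oxogermacra-4,11(13)-dien-12,6-olide | C=C1C(=O)O[C@@H]2/C=C(/C)[C@@H](O)CC(=O)[C@@](C)(O)[C@@H](O)[C@@H](OC(=O)/C(C)=C/C)[C@@H]12 | target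

**Step count and risks**
Total steps: 15. Longest linear sequence: 12 steps (1 → 3 → 4 → 5 → 7 → 13 → 15 → 16 → 17 → 18 → 19 → 23 → 24); the three-step branch 8 → 9 → 10 → 11 joins at step 8.

The riskiest step is the new ring expansion of step 14. The zinc alkoxide may fail to fragment, may lactonise onto the neighbouring ester, or may close the ring with the wrong C6/C7 configuration. The fallback sets out from 19 and uses known chemistry. Hypoiodite fragmentation (PhI(OAc)2, I2, visible light, CH2Cl2) generates the C1 alkoxy radical; β-scission toward the ester-stabilised allyl radical and iodine trapping give the seco keto-aldehyde allylic iodide F1. CrCl2 in THF/DMF at high dilution (Nozaki–Hiyama–Kishi allylation, aldehyde-selective, the established ring closure for germacranolides) then forms the C6–C7 bond and the chromium alkoxide lactonises. This returns to the route at 23.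

The second risk is the Piancatelli rearrangement of step 2. The ester-bearing vinyl group makes the carbinol of 3 slow to ionise and open to allylic transposition. The fallback sets out from 1. Ethynylmagnesium bromide (THF, 0 °C) gives the more easily ionised 1-(3-methylfuran-2-yl)prop-2-yn-1-ol F2. The same rearrangement (Dy(OTf)3, MeCN/H2O) gives trans-5-ethynyl-4-hydroxy-2-methylcyclopent-2-en-1-one F3. Markovnikov alkoxycarbonylation of the terminal alkyne (Pd(OAc)2, diphenyl(pyridin-2-yl)phosphane, methanesulfonic acid, CO, propan-2-ol, 50 °C) then builds the isopropyl acrylate and returns to the route at 4.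

The third risk is the samarium aldol of step 8. Enone 7 has an acidic C7–H, two other Michael acceptors and a γ-acyloxy enone that SmI2 can reduce. The fallback sets out from 10. Methylmagnesium bromide (THF, 0 °C) gives (3Z)-3-methyl-5-[(triethylsilyl)oxy]pent-3-en-2-one F4. Its kinetic lithium enolate (lithium diisopropylamide, THF, −78 °C) is transmetallated with anhydrous CeCl3, and the weakly basic cerium enolate adds 1,2 to 7 from the same face. This returns to the route at 13.

**Further compounds**
F1 | step 14 | seco keto-aldehyde (Z)-allylic iodide: 21 with CH2I in place of CH2ZnEt and C8 cis to CH2I, configurations (3S,8S,9S,10S) | O=C/C=C(C)\[C@@H](O[Si](C)(C)C(C)(C)C)CC(=O)[C@@]1(C)OC(C)(C)O[C@H]1[C@@H](OC(=O)/C(C)=C/C)/C=C(\CI)C(=O)OC(C)C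
F2 | step 2 | 1-(3-methylfuran-2-yl)prop-2-yn-1-ol, racemate (both enantiomers given) | C#C[C@@H](O)c1occc1C.C#C[C@H](O)c1occc1C
F3 | step 2 | (4RS,5SR)-5-ethynyl-4-hydroxy-2-methylcyclopent-2-en-1-one, trans racemate (both enantiomers given) | C#C[C@@H]1[C@@H](O)C=C(C)C1=O.C#C[C@H]1[C@H](O)C=C(C)C1=O
F4 | step 8 | (3Z)-3-methyl-5-[(triethylsilyl)oxy]pent-3-en-2-one | CC(=O)/C(C)=C\CO[Si](CC)(CC)CC
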